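Target ⇐ 3-unsubstituted, bis-silylated flavone: the 3-hydroxyl is added after ring closure (C3 lithiation, borylation, oxidation) and both silyl ethers are removed last with fluoride.
The strategy rests on ring C, where the carbonyl carbon C4 lies between C4a of ring A and the C3–C2 unit that ends on O1. Cutting C4a–C4, C4–C3 and O1–C2 gives an ortho-iodophenol, CO and an arylacetylene, joined in one palladium-catalysed carbonylative annulation.
Ring A piece: 3-hydroxy-4,5-dimethoxybenzaldehyde by TIPS ether, Baeyer–Villiger oxidation to the phenol, MOM ether, lithiation–iodination between the MOM and methoxy oxygens, MOM removal.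
Ring B piece: 2-(5-bromo-2-methoxyphenyl)acetic acid by Weinreb amide, isopropenyl Grignard addition, CBS reduction (sets the only stereocentre, R), TES ether, Sonogashira coupling, C-desilylation.
Ring order: rings A and B are bought as benzene rings; ring C is the only ring made, in the key step.

Key step: step 12

Assumption: the side-chain carbinol carbon is (R) as read from the SMILES; isopropenylmagnesium bromide (THF solution), trimethylsilylacetylene and carbon monoxide are bought and are numbered because their carbon atoms end up in the target.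

Step 1
Reactants: 1 3-hydroxy-4,5-dimethoxybenzaldehyde
Product: 2 3,4-dimethoxy-5-(triisopropylsilyloxy)benzaldehyde
Conditions: TIPSCl, imidazole, DMF, rt
Reagents that add atoms: chlorotriisopropylsilane, CC(C)[Si](Cl)(C(C)C)C(C)C
Why: Silylation of the phenol gives a bulky, non-coordinating ether that should survive the later acid, base and organolithium steps and block lithiation next to it in step 4.

Step 2
Reactants: 2 3,4-dimethoxy-5-(triisopropylsilyloxy)benzaldehyde
Product: 4 3,4-dimethoxy-5-(triisopropylsilyloxy)phenol, via aryl formate 3 (not isolated)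
Conditions: mCPBA, CH2Cl2, 0 °C → rt; then Et3N, MeOH, rt
Reagents that add atoms: 3-chloroperbenzoic acid, O=C(OO)c1cccc(Cl)c1
Why: Baeyer–Villiger (Dakin-type) oxidation, in which the electron-rich para-methoxy aryl group migrates to oxygen in preference to hydride and the formate is methanolysed under conditions too mild to cleave the aryl silyl ether.

Step 3
Reactants: 4 3,4-dimethoxy-5-(triisopropylsilyloxy)phenol
Product: 5 [3,4-dimethoxy-5-(methoxymethoxy)phenoxy]triisopropylsilane
Conditions: MOMCl, i-Pr2NEt, CH2Cl2, 0 °C → rt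
Reagents that add atoms: chloromethyl methyl ether, COCCl
Why: O-Alkylation of the phenol installs a MOM ether, a strong directing group for the lithiation that follows.

Step 4
Reactants: 5 [3,4-dimethoxy-5-(methoxymethoxy)phenoxy]triisopropylsilane
Product: 7 [4-iodo-2,3-dimethoxy-5-(methoxymethoxy)phenoxy]triisopropylsilane, via aryllithium 6 (not isolated)
Conditions: n-BuLi, THF, −20 → 0 °C; then I2, −78 °C → rt
Reagents that add atoms: iodine, [I][I]
Why: Directed ortho-lithiation should remove the one ring hydrogen flanked by two coordinating oxygens (OMOM and OMe), the other being shielded by the bulky silyl ether, and iodine traps the aryllithium.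

Step 5
Reactants: 7 [4-iodo-2,3-dimethoxy-5-(methoxymethoxy)phenoxy]triisopropylsilane
Product: 8 2-iodo-3,4-dimethoxy-5-(triisopropylsilyloxy)phenol
Conditions: HCl (cat.), MeOH, rt → 40 °C
Reagents that add atoms: none
Why: Acid-catalysed acetal exchange removes the phenolic MOM ether, while the aryl TIPS ether, the aryl iodide and the methyl ethers are stable to dilute methanolic HCl.

Step 6
Reactants: 9 2-(5-bromo-2-methoxyphenyl)acetic acid
Product: 11 2-(5-bromo-2-methoxyphenyl)-N-methoxy-N-methylacetamide, via acyl imidazole 10 (not isolated)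
Conditions: 1,1′-carbonyldiimidazole, CH2Cl2, rt; then MeNHOMe·HCl, rt
Reagents that add atoms: N,O-dimethylhydroxylamine hydrochloride, CNOC.Cl
Why: Amide formation through the acyl imidazole gives the Weinreb amide, which is needed for a single addition of the organomagnesium reagent.

Step 7
Reactants: 11 2-(5-bromo-2-methoxyphenyl)-N-methoxy-N-methylacetamide; 12 isopropenylmagnesium bromide (prop-1-en-2-ylmagnesium bromide)
Product: 14 1-(5-bromo-2-methoxyphenyl)-3-methylbut-3-en-2-one, via magnesium hemiaminal 13 (not isolated)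
Conditions: THF, −20 → 0 °C; inverse quench into cold dilute aq. HCl
Reagents that add atoms: none
Why: Weinreb ketone synthesis, in which the chelated tetrahedral adduct does not collapse until the acidic quench, so over-addition is avoided and the liberated N,O-dimethylhydroxylamine is protonated before it can add to the new enone.

Step 8
Reactants: 14 1-(5-bromo-2-methoxyphenyl)-3-methylbut-3-en-2-one
Product: 15 (2R)-1-(5-bromo-2-methoxyphenyl)-3-methylbut-3-en-2-ol
Conditions: (S)-Me-CBS oxazaborolidine [(S)-1-methyl-3,3-diphenyltetrahydro-1H,3H-pyrrolo[1,2-c][1,3,2]oxazaborole] (0.2 equiv), catecholborane, toluene, −78 °C; MeOH, then aq. NaOH work-up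
Reagents that add atoms: none
Why: Corey–Bakshi–Shibata reduction, in which the branched isopropenyl group should act as the large substituent against the arylmethyl CH2, so the (S)-catalyst delivers hydride to the face that gives the (R) alcohol (as acetophenone gives (R)-1-phenylethanol), and catecholborane at −78 °C should leave the alkene alone.

Step 9
Reactants: 15 (2R)-1-(5-bromo-2-methoxyphenyl)-3-methylbut-3-en-2-ol
Product: 16 {[(2R)-1-(5-bromo-2-methoxyphenyl)-3-methylbut-3-en-2-yl]oxy}triethylsilane
Conditions: TESCl, imidazole, CH2Cl2, 0 °C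
Reagents that add atoms: chlorotriethylsilane, CC[Si](Cl)(CC)CC
Why: Silylation masks the secondary allylic alcohol against acylpalladium species in step 12 and against the amide base in step 13, and the ether comes off with the aryl silyl ether in the last step.

Step 10
Reactants: 16 {[(2R)-1-(5-bromo-2-methoxyphenyl)-3-methylbut-3-en-2-yl]oxy}triethylsilane; 17 trimethylsilylacetylene
Product: 18 triethyl{[(2R)-1-{2-methoxy-5-[(trimethylsilyl)ethynyl]phenyl}-3-methylbut-3-en-2-yl]oxy}silane
Conditions: PdCl2(PhCN)2 (3 mol%), [HP(t-Bu)3]BF4 (6 mol%), CuI (2 mol%), i-Pr2NH, dioxane, rt → 40 °C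
Reagents that add atoms: none
Why: Sonogashira coupling, in which the bulky electron-rich tri-tert-butylphosphine lets zerovalent palladium insert into the electron-rich aryl bromide near room temperature while the silyl ether and the 1,1-disubstituted alkene stay inert.

Step 11
Reactants: 18 triethyl{[(2R)-1-{2-methoxy-5-[(trimethylsilyl)ethynyl]phenyl}-3-methylbut-3-en-2-yl]oxy}silane
Product: 19 triethyl{[(2R)-1-(5-ethynyl-2-methoxyphenyl)-3-methylbut-3-en-2-yl]oxy}silane
Conditions: K2CO3 (cat.), MeOH/THF, 0 °C → rt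
Reagents that add atoms: none
Why: Methanolysis of the alkynyl C–Si bond is far faster than cleavage of the secondary triethylsilyl ether, so the terminal alkyne should be released selectively.

Step 12
Reactants: 8 2-iodo-3,4-dimethoxy-5-(triisopropylsilyloxy)phenol; 19 triethyl{[(2R)-1-(5-ethynyl-2-methoxyphenyl)-3-methylbut-3-en-2-yl]oxy}silane; 20 carbon monoxide
Product: 23 5,6-dimethoxy-2-{4-methoxy-3-[(2R)-3-methyl-2-(triethylsilyloxy)but-3-en-1-yl]phenyl}-7-(triisopropylsilyloxy)-4H-chromen-4-one, via ortho-hydroxyaryl ynone 21 (not isolated), via enaminone 22 (not isolated)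
Conditions: PdCl2(dppf) (5 mol%), CO (20 bar), Et2NH, 120 °C
Reagents that add atoms: none
Why: Zerovalent palladium, formed from PdCl2(dppf) in the amine, inserts into the C4a–I bond of 8, CO insertion gives the aroylpalladium iodide, and coupling with the terminal alkyne forms C4a–C4 and C4–C3 in ynone 21. Diethylamine then adds to C2 of the ynone to give enaminone 22, and the phenol oxygen O1 attacks the same carbon and expels the amine, which forms O1–C2. The closest known reaction is the palladium-catalysed carbonylative coupling and cyclisation of ortho-iodophenols with terminal arylacetylenes to flavones. Ring C closes in a 6-endo sense by addition–elimination on the enaminone and not by 5-exo attack on the triple bond, so the aurone should be avoided. No stereocentre is formed, and the (R) carbinol centre of 19, held as its triethylsilyl ether, is not touched. The step needs carbonylative over direct alkynylation, which CO pressure and the absence of a copper salt favour, and the ring A pattern is fixed by the single C–I bond placed between the phenol oxygen and the C5 methoxy group in step 4.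

Step 13
Reactants: 23 5,6-dimethoxy-2-{4-methoxy-3-[(2R)-3-methyl-2-(triethylsilyloxy)but-3-en-1-yl]phenyl}-7-(triisopropylsilyloxy)-4H-chromen-4-one
Product: 26 3-hydroxy-5,6-dimethoxy-2-{4-methoxy-3-[(2R)-3-methyl-2-(triethylsilyloxy)but-3-en-1-yl]phenyl}-7-(triisopropylsilyloxy)-4H-chromen-4-one, via 3-lithioflavone 24 (not isolated), via flavon-3-ylboronate 25 (not isolated)
Conditions: LiN(i-Pr)2, THF, −78 °C; B(OMe)3, −78 → 0 °C; then H2O2 (30%), AcOH, 0 °C
Reagents that add atoms: hydrogen peroxide, OO
Why: The known lithiation–borylation–oxidation of flavones: the amide base removes the C3 hydrogen, the only vinylic hydrogen activated by both the C4 carbonyl and O1, the 3-lithio species is trapped on boron, and the C–B bond is oxidised to the enol without touching the isopropenyl group at 0 °C.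

Step 14
Reactants: 26 3-hydroxy-5,6-dimethoxy-2-{4-methoxy-3-[(2R)-3-methyl-2-(triethylsilyloxy)but-3-en-1-yl]phenyl}-7-(triisopropylsilyloxy)-4H-chromen-4-one
Product: 27 3,7-dihydroxy-2-{3-[(2R)-2-hydroxy-3-methylbut-3-en-1-yl]-4-methoxyphenyl}-5,6-dimethoxy-4H-chromen-4-one
Conditions: Bu4NF, AcOH, THF, 0 °C → rt
Reagents that add atoms: none
Why: Fluoride cleaves both silyl ethers, and the acetic acid buffer should keep the air-sensitive flavonol from standing as its dianion and leave the allylic carbinol centre unchanged.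

Compound list
1 | 3-hydroxy-4,5-dimethoxybenzaldehyde | COc1cc(C=O)cc(O)c1OC | starting material
2 | 3,4-dimethoxy-5-(triisopropylsilyloxy)benzaldehyde | COc1cc(C=O)cc(O[Si](C(C)C)(C(C)C)C(C)C)c1OC | intermediate
3 | 3,4-dimethoxy-5-(triisopropylsilyloxy)phenyl formate | COc1cc(OC=O)cc(O[Si](C(C)C)(C(C)C)C(C)C)c1OC | intermediate (not isolated)
4 | 3,4-dimethoxy-5-(triisopropylsilyloxy)phenol | COc1cc(O)cc(O[Si](C(C)C)(C(C)C)C(C)C)c1OC | intermediate
5 | [3,4-dimethoxy-5-(methoxymethoxy)phenoxy]triisopropylsilane | COCOc1cc(OC)c(OC)c(O[Si](C(C)C)(C(C)C)C(C)C)c1 | intermediate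
6 | [4-lithio-2,3-dimethoxy-5-(methoxymethoxy)phenoxy]triisopropylsilane | COCOc1c([Li])c(OC)c(OC)c(O[Si](C(C)C)(C(C)C)C(C)C)c1 | intermediate (not isolated)
7 | [4-iodo-2,3-dimethoxy-5-(methoxymethoxy)phenoxy]triisopropylsilane | COCOc1c(I)c(OC)c(OC)c(O[Si](C(C)C)(C(C)C)C(C)C)c1 | intermediate
8 | 2-iodo-3,4-dimethoxy-5-(triisopropylsilyloxy)phenol | Oc1cc(O[Si](C(C)C)(C(C)C)C(C)C)c(OC)c(OC)c1I | intermediate
9 | 2-(5-bromo-2-methoxyphenyl)acetic acid | COc1ccc(Br)cc1CC(=O)O | starting material
10 | 1-[2-(5-bromo-2-methoxyphenyl)acetyl]-1H-imidazole | COc1ccc(Br)cc1CC(=O)n1ccnc1 | intermediate (not isolated)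
11 | 2-(5-bromo-2-methoxyphenyl)-N-methoxy-N-methylacetamide | COc1ccc(Br)cc1CC(=O)N(C)OC | intermediate
12 | isopropenylmagnesium bromide | C=C(C)[Mg]Br | starting material
13 | bromomagnesium alkoxide of 1-(5-bromo-2-methoxyphenyl)-2-[methoxy(methyl)amino]-3-methylbut-3-en-2-ol (racemic) | C=C(C)C(Cc1cc(Br)ccc1OC)(O[Mg]Br)N(C)OC | intermediate (not isolated)
14 | 1-(5-bromo-2-methoxyphenyl)-3-methylbut-3-en-2-one | C=C(C)C(=O)Cc1cc(Br)ccc1OC | intermediate
15 | (2R)-1-(5-bromo-2-methoxyphenyl)-3-methylbut-3-en-2-ol | C=C(C)[C@H](O)Cc1cc(Br)ccc1OC | intermediate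
16 | {[(2R)-1-(5-bromo-2-methoxyphenyl)-3-methylbut-3-en-2-yl]oxy}triethylsilane | C=C(C)[C@H](O[Si](CC)(CC)CC)Cc1cc(Br)ccc1OC | intermediate
17 | trimethylsilylacetylene | C#C[Si](C)(C)C | starting material
18 | triethyl{[(2R)-1-{2-methoxy-5-[(trimethylsilyl)ethynyl]phenyl}-3-methylbut-3-en-2-yl]oxy}silane | C=C(C)[C@H](O[Si](CC)(CC)CC)Cc1cc(C#C[Si](C)(C)C)ccc1OC | intermediate
19 | triethyl{[(2R)-1-(5-ethynyl-2-methoxyphenyl)-3-methylbut-3-en-2-yl]oxy}silane | C=C(C)[C@H](O[Si](CC)(CC)CC)Cc1cc(C#C)ccc1OC | intermediate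
20 | carbon monoxide | [C-]#[O+] | starting material
21 | 1-[2-hydroxy-5,6-dimethoxy-4-(triisopropylsilyloxy)phenyl]-3-{4-methoxy-3-[(2R)-3-methyl-2-(triethylsilyloxy)but-3-en-1-yl]phenyl}prop-2-yn-1-one | C=C(C)[C@H](O[Si](CC)(CC)CC)Cc1cc(C#CC(=O)c2c(O)cc(O[Si](C(C)C)(C(C)C)C(C)C)c(OC)c2OC)ccc1OC | intermediate (not isolated)
22 | 3-(diethylamino)-1-[2-hydroxy-5,6-dimethoxy-4-(triisopropylsilyloxy)phenyl]-3-{4-methoxy-3-[(2R)-3-methyl-2-(triethylsilyloxy)but-3-en-1-yl]phenyl}prop-2-en-1-one (alkene geometry not controlled) | C=C(C)[C@H](O[Si](CC)(CC)CC)Cc1cc(C(=CC(=O)c2c(O)cc(O[Si](C(C)C)(C(C)C)C(C)C)c(OC)c2OC)N(CC)CC)ccc1OC | intermediate (not isolated)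
23 | 5,6-dimethoxy-2-{4-methoxy-3-[(2R)-3-methyl-2-(triethylsilyloxy)but-3-en-1-yl]phenyl}-7-(triisopropylsilyloxy)-4H-chromen-4-one | C=C(C)[C@H](O[Si](CC)(CC)CC)Cc1cc(-c2cc(=O)c3c(OC)c(OC)c(O[Si](C(C)C)(C(C)C)C(C)C)cc3o2)ccc1OC | intermediate
24 | 3-lithio derivative of 23 | C=C(C)[C@H](O[Si](CC)(CC)CC)Cc1cc(-c2oc3cc(O[Si](C(C)C)(C(C)C)C(C)C)c(OC)c(OC)c3c(=O)c2[Li])ccc1OC | intermediate (not isolated)
25 | dimethyl boronate at C3 of 23 (present as its lithium methoxide ate complex) | C=C(C)[C@H](O[Si](CC)(CC)CC)Cc1cc(-c2oc3cc(O[Si](C(C)C)(C(C)C)C(C)C)c(OC)c(OC)c3c(=O)c2B(OC)OC)ccc1OC | intermediate (not isolated)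
26 | 3-hydroxy-5,6-dimethoxy-2-{4-methoxy-3-[(2R)-3-methyl-2-(triethylsilyloxy)but-3-en-1-yl]phenyl}-7-(triisopropylsilyloxy)-4H-chromen-4-one | C=C(C)[C@H](O[Si](CC)(CC)CC)Cc1cc(-c2oc3cc(O[Si](C(C)C)(C(C)C)C(C)C)c(OC)c(OC)c3c(=O)c2O)ccc1OC | intermediate
27 | 3,7-dihydroxy-2-{3-[(2R)-2-hydroxy-3-methylbut-3-en-1-yl]-4-methoxyphenyl}-5,6-dimethoxy-4H-chromen-4-one | C=C(C)[C@H](O)Cc1cc(-c2oc3cc(O)c(OC)c(OC)c3c(=O)c2O)ccc1OC | target

Total step count: 14.
Longest linear sequence: 9 steps (from 9 through steps 6–14 to 27); the ring A branch (steps 1–5) joins at step 12.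

Steps most likely to fail

1. Step 12. The alkyne may couple to the arylpalladium species before CO inserts, which would lead on to a 2-arylbenzofuran. The ynone may also close 5-exo to the aurone, or the aryl silyl ether may be lost in hot diethylamine. The fallback sets out from 5 (with 19) and comes back at 23, reaching the same ynone 21 without palladium or CO. Compound 5 would be lithiated as in step 4 and the aryllithium 6 quenched with DMF instead of iodine to give 2,3-dimethoxy-6-(methoxymethoxy)-4-(triisopropylsilyloxy)benzaldehyde F1. HCl in MeOH at rt would remove the MOM group, which is labile next to the formyl group, to give 6-hydroxy-2,3-dimethoxy-4-(triisopropylsilyloxy)benzaldehyde F2. Alkyne 19 would be deprotonated with n-BuLi (THF, −78 °C) to its lithium acetylide F3. A little over two equivalents of it (one is consumed by the phenol) would add to F2 to give the propargylic alcohol F4 as a mixture of carbinol epimers. MnO2 in CH2Cl2 would oxidise the benzylic, propargylic carbinol to 21, and Et2NH in EtOH (rt → 50 °C) would take 21 through 22 to 23.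

2. Step 13. The 3-lithiated pyranone may ring-open to the ynone phenoxide before boron traps it, metalation may occur at other sites, or the flavonol may degrade during the peroxide treatment. The fallback sets out from 23 and comes back at 26 without a C3 carbanion. 1,4-Reduction with LiBH(s-Bu)3 (THF, −78 °C) would give the flavanone lithium enolate F5. It would be hydroxylated in the same flask with 2-(phenylsulfonyl)-3-phenyloxaziridine to the trans-3-hydroxyflavanone F6 (both trans diastereomers). Dess–Martin periodinane (NaHCO3, CH2Cl2, rt) would oxidise the C3 carbinol to the 3,4-dione, the keto tautomer of 26, which enolises to 26.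

3. Step 8. The isopropenyl and arylmethyl flanks of the ketone may be discriminated too weakly, giving low enantiomeric purity, or the borane may reduce the enone in the conjugate sense. The fallback sets out from 14 and comes back at 15. Luche reduction (NaBH4, CeCl3·7H2O, MeOH, 0 °C) would give the racemic 1-(5-bromo-2-methoxyphenyl)-3-methylbut-3-en-2-ol F7. Sharpless kinetic resolution (Ti(Oi-Pr)4, L-(+)-diisopropyl tartrate, t-BuOOH 0.6 equiv, 4 Å sieves, CH2Cl2, −20 °C) should epoxidise the (S) alcohol faster, to the epoxy alcohol F8. The unreacted (R) alcohol 15 would be separated by chromatography.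

Further compounds
F1 | step 12 | 2,3-dimethoxy-6-(methoxymethoxy)-4-(triisopropylsilyloxy)benzaldehyde | COCOc1cc(O[Si](C(C)C)(C(C)C)C(C)C)c(OC)c(OC)c1C=O
F2 | step 12 | 6-hydroxy-2,3-dimethoxy-4-(triisopropylsilyloxy)benzaldehyde | Oc1cc(O[Si](C(C)C)(C(C)C)C(C)C)c(OC)c(OC)c1C=O
F3 | step 12 | lithium acetylide of 19 | C=C(C)[C@H](O[Si](CC)(CC)CC)Cc1cc(C#C[Li])ccc1OC
F4 | step 12 | 2-(1-hydroxy-3-{4-methoxy-3-[(2R)-3-methyl-2-(triethylsilyloxy)but-3-en-1-yl]phenyl}prop-2-yn-1-yl)-3,4-dimethoxy-5-(triisopropylsilyloxy)phenol (both carbinol epimers) | C=C(C)[C@H](O[Si](CC)(CC)CC)Cc1cc(C#CC(O)c2c(O)cc(O[Si](C(C)C)(C(C)C)C(C)C)c(OC)c2OC)ccc1OC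
F5 | step 13 | lithium enolate of 5,6-dimethoxy-2-{4-methoxy-3-[(2R)-3-methyl-2-(triethylsilyloxy)but-3-en-1-yl]phenyl}-7-(triisopropylsilyloxy)chroman-4-one (both C2 epimers) | C=C(C)[C@H](O[Si](CC)(CC)CC)Cc1cc(C2Oc3cc(O[Si](C(C)C)(C(C)C)C(C)C)c(OC)c(OC)c3C(O[Li])=C2)ccc1OC
F6 | step 13 | trans-3-hydroxy-5,6-dimethoxy-2-{4-methoxy-3-[(2R)-3-methyl-2-(triethylsilyloxy)but-3-en-1-yl]phenyl}-7-(triisopropylsilyloxy)chroman-4-one (2,3-trans, both trans diastereomers) | C=C(C)[C@H](O[Si](CC)(CC)CC)Cc1cc(C2Oc3cc(O[Si](C(C)C)(C(C)C)C(C)C)c(OC)c(OC)c3C(=O)C2O)ccc1OC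
F7 | step 8 | racemic 1-(5-bromo-2-methoxyphenyl)-3-methylbut-3-en-2-ol | C=C(C)C(O)Cc1cc(Br)ccc1OC
F8 | step 8 | (1S)-2-(5-bromo-2-methoxyphenyl)-1-[(2R)-2-methyloxiran-2-yl]ethan-1-ol | C[C@@]1(CO1)[C@@H](O)Cc1cc(Br)ccc1OC
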